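The second is the unit I want here: a rate constant times a concentration is a rate per second, and its inverse is a lifetime.

| setting | maple | cedar | birch | alder |
|---|---|---|---|---|
| E | 1.0 mM (fed, over 10 s) | 1.0 mM | 1.0 mM | 1.0 mM (in portions, 3, over 10 s) |
| G | 1.50 mM | 1.50 mM (fed, over 10 s) | 1.50 mM | 1.50 mM |
| time | 15 s | 15 s | 15 s | 15 s |
| remark | the addition at 30 °C, then warmed to 60 °C; the feed brings no volume worth counting | all else is in the flask from the start; the feed brings no volume worth counting | everything together at the start | first portion at the start, last at 10 s |
| temperature |  | 60 °C | 60 °C | 60 °C |

    E + G → Z + X (k1 = 600 L mol⁻¹ s⁻¹, Ea1 = 48.0 kJ mol⁻¹)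
    E + Z → E.Z (k2 = 93 L mol⁻¹ s⁻¹, Ea2 = 57.0 kJ mol⁻¹)
    G + Z → D + X (k3 = 640 L mol⁻¹ s⁻¹, Ea3 = 35.0 kJ mol⁻¹)
    (constants at 60 °C)

- a species is counted by the E in it: one E.Z counts as two
- the list of constants is for 60 °C, to be carried to other temperatures by the activation energies

1. the flask with the highest amount of Z, in percent of the E charged ("all alike" if they lie within 1.5 percentage points) (maple / cedar / birch / alder / all alike)
2. final Z, as a percentage of the E charged, in maple
3. final Z, as a percentage of the E charged, in cedar
4. final Z, as a percentage of the E charged, in birch
5. final Z, as a percentage of the E charged, in alder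

E meets G to give Z, and Z meets the same G to give D. The rate of making Z is the constant of E + G times E times G, and the rate of using it is the constant of G + Z times Z times G, so G cancels from their ratio. With E + Z set aside, its constant being smaller than that of G + Z, Z gains while E/Z stands above the selectivity factor s, the constant of G + Z over that of E + G: 1.07 at 60 °C. Carried to 30 °C by the activation energies, s becomes 1.70, which is larger, so cold raises the bar for Z.

What cold can do is keep E waiting. The lifetime of E against the whole charge of G is 1.11 s at 60 °C, far shorter than the feed of 10 s. At 30 °C it is 6.17 s, longer though still below the feed. So E should pile up in maple and reach the warm stage with E/Z still high. Ranking the flasks by this lifetime, taken at the whole charge of G even in cedar, where G is fed, I commit to maple, and by hand I go no further.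

The forecast also names maple, with 21.8% of Z there, 17.1% in cedar, 16.4% in birch and 15.8% in alder. Its ground is that cooling “favours Z formation over its further reaction”. There we differ, since my s rises on cooling and I credit the waiting E.

The flasks end with 23.3% of Z in maple, 17.1% in cedar, 17.8% in birch and 16.2% in alder, so maple stands highest. At the change of temperature at 10.0 s, maple holds 57.5% of E against 21.0% of Z, an E/Z of 2.74, above s at 60 °C, and Z in maple goes from there to 23.3%. In alder, just before the last addition at 10.0 s, E stands at 5.61% and Z at 9.88%, an E/Z of 0.568, under the 1.07 of s.

All constants come from no measurement; the result is computed.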